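**Retrosynthetic overview**
1. Target ⇐ desilylation of its allylic silyl ether ⇐ closure of the second dihydrobenzofuran (rings B/C): the ring C phenol adds 5-exo to the para-alkoxybenzylic carbon of ring B (an O-alkyl quinone methide cation, oxa-Michael type), trans.
2. That open precursor ⇐ Evans syn-aldol union of a ring C arylacetyl oxazolidinone with the AB aldehyde (a diacetyl-protected 2-aryl-3-hydroxymethyl-7-methoxy-dihydrobenzofuran-5-carbaldehyde), then reductive removal of the auxiliary.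
3. AB aldehyde ⇐ formylation of the 5-bromo-dihydrobenzofuran ⇐ key ring closure: intramolecular oxa-Michael (1,6-) addition of the ring B phenoxide to a para-quinone methide of ring A, set up by an Evans syn-aldol (ring B arylacetyl imide + silyl-vanillin), reduction and acetylation.
4. Building blocks: 5-bromo-2-hydroxy-3-methoxybenzaldehyde (ring B), vanillin (ring A), 5-bromovanillin (ring C), (S)-4-benzyl-oxazolidin-2-one (sets both C3 centres); both C2 centres follow from the trans-selective ring closures.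
5. Ring order: the dihydrobenzofuran of rings A/B is formed first (before the fragment union), the dihydrobenzofuran of rings B/C second (after it).

Assumption: an α-aryl N-acyl oxazolidinone follows the same Evans syn facial sense as the N-propionyl imide; TBS = tert-butyldimethylsilyl, TIPS = triisopropylsilyl, TBDPS = tert-butyldiphenylsilyl (TBSO, TIPSO, TBDPSO are the silyloxy groups).

**Ring B / AB branch**

Step 1
Reactants: 1 5-bromo-2-hydroxy-3-methoxybenzaldehyde
Product: 2 5-bromo-3-methoxy-2-(TBSO)benzaldehyde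
Conditions: TBSCl, imidazole, DMF, rt
Reagents that add atoms: tert-butyldimethylsilyl chloride CC(C)(C)[Si](C)(C)Cl
Why: O-silylation (silyl ether protection) of the phenol; TBS is chosen because it is the more fluoride-labile of the two aryl silyl ethers present in step 10.

Step 2
Reactants: 2 5-bromo-3-methoxy-2-(TBSO)benzaldehyde
Product: 3 (4-bromo-2-ethenyl-6-methoxyphenoxy)(tert-butyl)dimethylsilane
Conditions: Ph3PCH3Br, KOt-Bu, THF, 0 °C; then 2, 0 °C → rt
Reagents that add atoms: methyltriphenylphosphonium bromide C[P+](c1ccccc1)(c1ccccc1)c1ccccc1.[Br-]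
Why: Wittig methylenation turns the aldehyde into a styrene, the handle for a one-carbon-longer side chain, under conditions the aryl bromide and silyl ether tolerate.

Step 3
Reactants: 3 (4-bromo-2-ethenyl-6-methoxyphenoxy)(tert-butyl)dimethylsilane
Product: 5 2-[5-bromo-3-methoxy-2-(TBSO)phenyl]ethanol, via B-alkyl-9-BBN adduct 4 (not isolated)
Conditions: 9-BBN, THF, 0 °C → rt; then NaBO3·4H2O, H2O, rt
Reagents that add atoms: sodium perborate tetrahydrate (NaBO3·4H2O, drawn as the peroxoborate dianion) [Na+].[Na+].O[B-]1(O)OO[B-](O)(O)OO1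
Why: anti-Markovnikov hydroboration–oxidation of the styrene gives the primary alcohol under conditions too mild to cleave the aryl silyl ether or touch the aryl bromide.

Step 4
Reactants: 5 2-[5-bromo-3-methoxy-2-(TBSO)phenyl]ethanol
Product: 7 2-[5-bromo-3-methoxy-2-(TBSO)phenyl]acetic acid, via arylacetaldehyde 6 (not isolated)
Conditions: TEMPO (cat.), PhI(OAc)2, MeCN/H2O (1:1), rt
Reagents that add atoms: water O
Why: TEMPO/hypervalent-iodine oxidation takes the primary alcohol through the aldehyde hydrate to the arylacetic acid without acid or base strong enough to remove the silyl ether.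

Step 5
Reactants: 7 2-[5-bromo-3-methoxy-2-(TBSO)phenyl]acetic acid; 8 (S)-4-benzyl-1,3-oxazolidin-2-one
Product: 10 (S)-4-benzyl-3-{2-[5-bromo-3-methoxy-2-(TBSO)phenyl]acetyl}-1,3-oxazolidin-2-one, via mixed pivalic anhydride 9 (not isolated)
Conditions: PivCl, Et3N, THF, −20 °C; then 8, LiCl, rt
Reagents that add atoms: none
Why: N-acylation of the oxazolidinone through the mixed pivalic anhydride (LiCl/Et3N variant) installs the Evans auxiliary without a strong base.

Step 6
Reactants: 11 vanillin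
Product: 12 3-methoxy-4-(TIPSO)benzaldehyde
Conditions: TIPSCl, imidazole, DMF, rt
Reagents that add atoms: triisopropylsilyl chloride CC(C)[Si](Cl)(C(C)C)C(C)C
Why: O-silylation of the phenol; the bulkier TIPS ether is cleaved by fluoride more slowly than the ring B TBS ether, which orders the events of step 10.

Step 7
Reactants: 10 (S)-4-benzyl-3-{2-[5-bromo-3-methoxy-2-(TBSO)phenyl]acetyl}-1,3-oxazolidin-2-one; 12 3-methoxy-4-(TIPSO)benzaldehyde
Product: 14 (S)-4-benzyl-3-{(2S,3S)-2-[5-bromo-3-methoxy-2-(TBSO)phenyl]-3-hydroxy-3-[3-methoxy-4-(TIPSO)phenyl]propanoyl}-1,3-oxazolidin-2-one, via (Z)-dibutylboron enolate 13 (not isolated)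
Conditions: Bu2BOTf, i-Pr2NEt, CH2Cl2, 0 °C; 12, −78 → 0 °C; then pH 7 buffer, MeOH, H2O2, 0 °C
Reagents that add atoms: none
Why: Evans syn-aldol reaction, in which the (Z)-boron enolate reacts through a Zimmerman–Traxler chair on the face away from the benzyl group; this sets the α-carbon (later C3 of the first dihydrobenzofuran) and a syn carbinol centre that is erased in step 10.

Step 8
Reactants: 14 the syn-aldol adduct
Product: 15 (1S,2R)-2-[5-bromo-3-methoxy-2-(TBSO)phenyl]-1-[3-methoxy-4-(TIPSO)phenyl]propane-1,3-diol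
Conditions: LiBH4, MeOH (1 equiv), THF, 0 °C
Reagents that add atoms: none
Why: reductive cleavage of the N-acyl oxazolidinone gives the 1,3-diol and returns the auxiliary; the α-centre keeps its geometry (its descriptor changes from S to R only by priority) and is no longer acidic.

Step 9
Reactants: 15 the 1,3-diol
Product: 16 (1S,2R)-2-[5-bromo-3-methoxy-2-(TBSO)phenyl]-1-[3-methoxy-4-(TIPSO)phenyl]propane-1,3-diyl diacetate
Conditions: Ac2O, pyridine, DMAP (cat.), CH2Cl2, rt
Reagents that add atoms: acetic anhydride CC(=O)OC(C)=O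
Why: acetylation makes the benzylic oxygen a leaving group for quinone methide formation and protects the primary alcohol.

Step 10
Reactants: 16 the diacetate
Product: 20 [(2S,3R)-2-(4-acetoxy-3-methoxyphenyl)-5-bromo-7-methoxy-2,3-dihydro-1-benzofuran-3-yl]methyl acetate, via bis-phenol diacetate 17 (not isolated), via para-quinone methide 18 (not isolated), via cyclised phenol 19 (not isolated)
Conditions: Bu4NF (2.5 equiv), THF, −20 → 0 °C; then Ac2O, Et3N, DMAP (cat.), 0 °C
Reagents that add atoms: acetic anhydride CC(=O)OC(C)=O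
Why: key ring closure, in which fluoride frees the ring B phenoxide and then the ring A phenoxide, the latter expels the benzylic acetate (1,6-elimination) to the para-quinone methide, and the ring B phenoxide adds to it in a 5-exo intramolecular oxa-Michael (1,6-conjugate) addition that places the aryl group trans to the C3 substituent (2S,3R, reversible and therefore thermodynamic) before Ac2O caps the freed phenol.

Step 11
Reactants: 20 the bromo-dihydrobenzofuran diacetate
Product: 21 [(2S,3R)-2-(4-acetoxy-3-methoxyphenyl)-5-formyl-7-methoxy-2,3-dihydro-1-benzofuran-3-yl]methyl acetate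
Conditions: Pd(OAc)2 (1 mol%), n-BuP(1-adamantyl)2 (3 mol%), TMEDA, CO/H2 (1:1, 5 bar), toluene, 100 °C
Reagents that add atoms: carbon monoxide [C-]#[O+]
Why: palladium-catalysed reductive carbonylation (formylation) of the unhindered aryl bromide, via oxidative addition to zerovalent palladium, CO insertion and hydrogenolysis of the acyl-palladium; the acetates and both stereocentres are inert.

**Ring C branch**

Step 12
Reactants: 22 5-bromovanillin (3-bromo-4-hydroxy-5-methoxybenzaldehyde)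
Product: 23 3-bromo-5-methoxy-4-(TBSO)benzaldehyde
Conditions: TBSCl, imidazole, DMF, rt
Reagents that add atoms: tert-butyldimethylsilyl chloride CC(C)(C)[Si](C)(C)Cl
Why: O-silylation protects the phenol as an ether that later falls to K2CO3/MeOH while alkyl silyl ethers stay.

Step 13
Reactants: 23 3-bromo-5-methoxy-4-(TBSO)benzaldehyde
Product: 24 ethyl (E)-3-[3-bromo-5-methoxy-4-(TBSO)phenyl]prop-2-enoate
Conditions: Ph3P=CHCO2Et, toluene, 80 °C
Reagents that add atoms: ethyl (triphenylphosphoranylidene)acetate CCOC(=O)C=P(c1ccccc1)(c1ccccc1)c1ccccc1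
Why: Wittig olefination with a stabilised ylide gives the (E)-enoate selectively under neutral conditions.

Step 14
Reactants: 24 the (E)-enoate
Product: 25 (E)-3-[3-bromo-5-methoxy-4-(TBSO)phenyl]prop-2-en-1-ol
Conditions: i-Bu2AlH (2.5 equiv), CH2Cl2, −78 °C; aq. KNaC4H4O6 work-up
Reagents that add atoms: none
Why: 1,2-reduction of the enoate with i-Bu2AlH gives the allylic alcohol with the (E)-alkene retained.

Step 15
Reactants: 25 the allylic alcohol
Product: 26 {2-bromo-4-[(E)-3-(TBDPSO)prop-1-en-1-yl]-6-methoxyphenoxy}(tert-butyl)dimethylsilane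
Conditions: TBDPSCl, imidazole, CH2Cl2, 0 °C → rt
Reagents that add atoms: tert-butyldiphenylsilyl chloride CC(C)(C)[Si](Cl)(c1ccccc1)c1ccccc1
Why: silylation gives a primary TBDPS ether that survives silyl triflate, K2CO3/MeOH and catalytic acid and comes off with fluoride last.

Step 16
Reactants: 26 the aryl bromide
Product: 27 tert-butyl 2-{3-methoxy-2-(TBSO)-5-[(E)-3-(TBDPSO)prop-1-en-1-yl]phenyl}acetate
Conditions: BrCH2CO2t-Bu, Zn, THF (gives BrZnCH2CO2t-Bu); then 26, Pd(dba)2 (2 mol%), P(t-Bu)3 (2 mol%), THF, rt → 50 °C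
Reagents that add atoms: tert-butyl bromoacetate (used as its zinc reagent) CC(C)(C)OC(=O)CBr
Why: Negishi-type α-arylation of the Reformatsky zinc enolate forges the aryl–CH2 bond at the carbon that bore bromine under neutral conditions that leave both silyl ethers and the (E)-alkene alone.

Step 17
Reactants: 27 the tert-butyl ester
Product: 29 2-{3-methoxy-2-(TBSO)-5-[(E)-3-(TBDPSO)prop-1-en-1-yl]phenyl}acetic acid, via trimethylsilyl ester 28 (not isolated)
Conditions: TMSOTf, 2,6-lutidine, CH2Cl2, 0 °C; then H2O (pH 5 buffer)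
Reagents that add atoms: none
Why: silyl-triflate-mediated tert-butyl ester cleavage (loss of isobutene, then hydrolysis of the silyl ester on work-up) avoids the protic acid that would ionise the cinnamyl ether.

Step 18
Reactants: 29 the arylacetic acid; 8 (S)-4-benzyl-1,3-oxazolidin-2-one
Product: 31 (S)-4-benzyl-3-(2-{3-methoxy-2-(TBSO)-5-[(E)-3-(TBDPSO)prop-1-en-1-yl]phenyl}acetyl)-1,3-oxazolidin-2-one, via mixed pivalic anhydride 30 (not isolated)
Conditions: PivCl, Et3N, THF, −20 °C; then 8, LiCl, rt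
Reagents that add atoms: none
Why: N-acylation of the auxiliary through the mixed anhydride, as in step 5.

**Fragment union and endgame**

Step 19
Reactants: 31 the ring C imide; 21 the AB aldehyde
Product: 33 [(2S,3R)-2-(4-acetoxy-3-methoxyphenyl)-5-{(1S,2S)-3-[(S)-4-benzyl-2-oxo-1,3-oxazolidin-3-yl]-1-hydroxy-2-[3-methoxy-2-(TBSO)-5-((E)-3-(TBDPSO)prop-1-en-1-yl)phenyl]-3-oxopropyl}-7-methoxy-2,3-dihydro-1-benzofuran-3-yl]methyl acetate, via (Z)-dibutylboron enolate 32 (not isolated)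
Conditions: Bu2BOTf, i-Pr2NEt, CH2Cl2, 0 °C; 21, −78 → 0 °C; then pH 7 buffer, MeOH, H2O2, 0 °C
Reagents that add atoms: none
Why: fragment union by a second Evans syn-aldol reaction with the same auxiliary and facial sense as step 7, so the α-carbon (later C3 of the second dihydrobenzofuran) has the required configuration while the carbinol centre is again temporary.

Step 20
Reactants: 33 the aldol adduct
Product: 35 (1S,2R)-1-[(2S,3R)-2-(4-hydroxy-3-methoxyphenyl)-3-(hydroxymethyl)-7-methoxy-2,3-dihydro-1-benzofuran-5-yl]-2-{2-hydroxy-3-methoxy-5-[(E)-3-(TBDPSO)prop-1-en-1-yl]phenyl}propane-1,3-diol, via ring C silyl ether 34 (not isolated)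
Conditions: LiBH4, MeOH, THF, 0 °C → rt; then K2CO3, MeOH, rt
Reagents that add atoms: none
Why: LiBH4 reduces the imide to the primary alcohol and cleaves both acetates reductively, and K2CO3/MeOH then removes the phenolic TBS ether (the alkyl TBDPS ether survives), freeing the ring C phenol for ring closure.

Step 21
Reactants: 35 the open diol with free ring C phenol
Product: 37 [(2S,3R)-2-[(2S,3R)-2-(4-hydroxy-3-methoxyphenyl)-3-(hydroxymethyl)-7-methoxy-2,3-dihydro-1-benzofuran-5-yl]-7-methoxy-5-[(E)-3-(TBDPSO)prop-1-en-1-yl]-2,3-dihydro-1-benzofuran-3-yl]methanol, via O-alkyl quinone methide cation 36 (not isolated)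
Conditions: TsOH·H2O (0.2 equiv), MeCN (0.01 M), 0 °C → rt
Reagents that add atoms: none
Why: acid-catalysed ionisation of the para-alkoxybenzylic alcohol gives the O-alkyl quinone methide cation of ring B, to which the ring C phenol adds 5-exo in an intramolecular oxa-Michael-type (1,6-conjugate) addition, the aryl group ending trans to the C3 hydroxymethyl (2S,3R) under kinetic and thermodynamic control while the C3 centre is untouched.

Step 22
Reactants: 37 the TBDPS ether of the target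
Product: 38 (E)-3-[(2S,3R)-2-[(2S,3R)-2-(4-hydroxy-3-methoxyphenyl)-3-(hydroxymethyl)-7-methoxy-2,3-dihydro-1-benzofuran-5-yl]-3-(hydroxymethyl)-7-methoxy-2,3-dihydro-1-benzofuran-5-yl]prop-2-en-1-ol
Conditions: Bu4NF, AcOH, THF, rt
Reagents that add atoms: none
Why: fluoride cleavage of the primary silyl ether, buffered with AcOH so the phenols stay protonated, releases the (E)-allylic alcohol and gives the target.

**Compound list**
1 | 5-bromo-2-hydroxy-3-methoxybenzaldehyde | COc1cc(Br)cc(C=O)c1O | starting material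
2 | 5-bromo-3-methoxy-2-(TBSO)benzaldehyde | COc1cc(Br)cc(C=O)c1O[Si](C)(C)C(C)(C)C | intermediate
3 | (4-bromo-2-ethenyl-6-methoxyphenoxy)(tert-butyl)dimethylsilane | COc1cc(Br)cc(C=C)c1O[Si](C)(C)C(C)(C)C | intermediate
4 | 9-{2-[5-bromo-3-methoxy-2-(TBSO)phenyl]ethyl}-9-borabicyclo[3.3.1]nonane | COc1cc(Br)cc(CCB2C3CCCC2CCC3)c1O[Si](C)(C)C(C)(C)C | intermediate (not isolated)
5 | 2-[5-bromo-3-methoxy-2-(TBSO)phenyl]ethanol | COc1cc(Br)cc(CCO)c1O[Si](C)(C)C(C)(C)C | intermediate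
6 | 2-[5-bromo-3-methoxy-2-(TBSO)phenyl]acetaldehyde | COc1cc(Br)cc(CC=O)c1O[Si](C)(C)C(C)(C)C | intermediate (not isolated)
7 | 2-[5-bromo-3-methoxy-2-(TBSO)phenyl]acetic acid | COc1cc(Br)cc(CC(=O)O)c1O[Si](C)(C)C(C)(C)C | intermediate
8 | (S)-4-benzyl-1,3-oxazolidin-2-one | O=C1N[C@@H](Cc2ccccc2)CO1 | starting material
9 | mixed anhydride of 7 with pivalic acid | CC(C)(C)C(=O)OC(=O)Cc1cc(Br)cc(OC)c1O[Si](C)(C)C(C)(C)C | intermediate (not isolated)
10 | (S)-4-benzyl-3-{2-[5-bromo-3-methoxy-2-(TBSO)phenyl]acetyl}-1,3-oxazolidin-2-one (ring B imide) | O=C(Cc1cc(Br)cc(OC)c1O[Si](C)(C)C(C)(C)C)N1C(=O)OC[C@@H]1Cc1ccccc1 | intermediate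
11 | vanillin | COc1cc(C=O)ccc1O | starting material
12 | 3-methoxy-4-(TIPSO)benzaldehyde | COc1cc(C=O)ccc1O[Si](C(C)C)(C(C)C)C(C)C | intermediate
13 | (Z)-dibutylboron enolate of 10 | CCCCB(CCCC)O/C(=C\c1cc(Br)cc(OC)c1O[Si](C)(C)C(C)(C)C)N1C(=O)OC[C@@H]1Cc1ccccc1 | intermediate (not isolated)
14 | (S)-4-benzyl-3-{(2S,3S)-2-[5-bromo-3-methoxy-2-(TBSO)phenyl]-3-hydroxy-3-[3-methoxy-4-(TIPSO)phenyl]propanoyl}-1,3-oxazolidin-2-one | O=C(N1C(=O)OC[C@@H]1Cc1ccccc1)[C@@H](c1cc(Br)cc(OC)c1O[Si](C)(C)C(C)(C)C)[C@H](O)c1ccc(O[Si](C(C)C)(C(C)C)C(C)C)c(OC)c1 | intermediate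
15 | (1S,2R)-2-[5-bromo-3-methoxy-2-(TBSO)phenyl]-1-[3-methoxy-4-(TIPSO)phenyl]propane-1,3-diol | OC[C@@H](c1cc(Br)cc(OC)c1O[Si](C)(C)C(C)(C)C)[C@H](O)c1ccc(O[Si](C(C)C)(C(C)C)C(C)C)c(OC)c1 | intermediate
16 | (1S,2R)-2-[5-bromo-3-methoxy-2-(TBSO)phenyl]-1-[3-methoxy-4-(TIPSO)phenyl]propane-1,3-diyl diacetate | CC(=O)OC[C@@H](c1cc(Br)cc(OC)c1O[Si](C)(C)C(C)(C)C)[C@H](OC(C)=O)c1ccc(O[Si](C(C)C)(C(C)C)C(C)C)c(OC)c1 | intermediate
17 | (1S,2R)-2-(5-bromo-2-hydroxy-3-methoxyphenyl)-1-(4-hydroxy-3-methoxyphenyl)propane-1,3-diyl diacetate (present as its phenoxides) | CC(=O)OC[C@@H](c1cc(Br)cc(OC)c1O)[C@H](OC(C)=O)c1ccc(O)c(OC)c1 | intermediate (not isolated)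
18 | (R)-2-(5-bromo-2-hydroxy-3-methoxyphenyl)-3-(3-methoxy-4-oxocyclohexa-2,5-dien-1-ylidene)propyl acetate (para-quinone methide of ring A) | CC(=O)OC[C@@H](c1cc(Br)cc(OC)c1O)C=C1C=CC(=O)C(OC)=C1 | intermediate (not isolated)
19 | [(2S,3R)-5-bromo-2-(4-hydroxy-3-methoxyphenyl)-7-methoxy-2,3-dihydro-1-benzofuran-3-yl]methyl acetate | COc1cc([C@H]2Oc3c(OC)cc(Br)cc3[C@@H]2COC(C)=O)ccc1O | intermediate (not isolated)
20 | [(2S,3R)-2-(4-acetoxy-3-methoxyphenyl)-5-bromo-7-methoxy-2,3-dihydro-1-benzofuran-3-yl]methyl acetate | COc1cc([C@H]2Oc3c(OC)cc(Br)cc3[C@@H]2COC(C)=O)ccc1OC(C)=O | intermediate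
21 | [(2S,3R)-2-(4-acetoxy-3-methoxyphenyl)-5-formyl-7-methoxy-2,3-dihydro-1-benzofuran-3-yl]methyl acetate (AB aldehyde) | COc1cc([C@H]2Oc3c(OC)cc(C=O)cc3[C@@H]2COC(C)=O)ccc1OC(C)=O | intermediate
22 | 5-bromovanillin | COc1cc(C=O)cc(Br)c1O | starting material
23 | 3-bromo-5-methoxy-4-(TBSO)benzaldehyde | COc1cc(C=O)cc(Br)c1O[Si](C)(C)C(C)(C)C | intermediate
24 | ethyl (E)-3-[3-bromo-5-methoxy-4-(TBSO)phenyl]prop-2-enoate | CCOC(=O)/C=C/c1cc(Br)c(O[Si](C)(C)C(C)(C)C)c(OC)c1 | intermediate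
25 | (E)-3-[3-bromo-5-methoxy-4-(TBSO)phenyl]prop-2-en-1-ol | OC/C=C/c1cc(Br)c(O[Si](C)(C)C(C)(C)C)c(OC)c1 | intermediate
26 | {2-bromo-4-[(E)-3-(TBDPSO)prop-1-en-1-yl]-6-methoxyphenoxy}(tert-butyl)dimethylsilane | COc1cc(/C=C/CO[Si](c2ccccc2)(c2ccccc2)C(C)(C)C)cc(Br)c1O[Si](C)(C)C(C)(C)C | intermediate
27 | tert-butyl 2-{3-methoxy-2-(TBSO)-5-[(E)-3-(TBDPSO)prop-1-en-1-yl]phenyl}acetate | COc1cc(/C=C/CO[Si](c2ccccc2)(c2ccccc2)C(C)(C)C)cc(CC(=O)OC(C)(C)C)c1O[Si](C)(C)C(C)(C)C | intermediate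
28 | trimethylsilyl ester of 29 | COc1cc(/C=C/CO[Si](c2ccccc2)(c2ccccc2)C(C)(C)C)cc(CC(=O)O[Si](C)(C)C)c1O[Si](C)(C)C(C)(C)C | intermediate (not isolated)
29 | 2-{3-methoxy-2-(TBSO)-5-[(E)-3-(TBDPSO)prop-1-en-1-yl]phenyl}acetic acid | COc1cc(/C=C/CO[Si](c2ccccc2)(c2ccccc2)C(C)(C)C)cc(CC(=O)O)c1O[Si](C)(C)C(C)(C)C | intermediate
30 | mixed anhydride of 29 with pivalic acid | COc1cc(/C=C/CO[Si](c2ccccc2)(c2ccccc2)C(C)(C)C)cc(CC(=O)OC(=O)C(C)(C)C)c1O[Si](C)(C)C(C)(C)C | intermediate (not isolated)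
31 | (S)-4-benzyl-3-(2-{3-methoxy-2-(TBSO)-5-[(E)-3-(TBDPSO)prop-1-en-1-yl]phenyl}acetyl)-1,3-oxazolidin-2-one (ring C imide) | COc1cc(/C=C/CO[Si](c2ccccc2)(c2ccccc2)C(C)(C)C)cc(CC(=O)N2C(=O)OC[C@@H]2Cc2ccccc2)c1O[Si](C)(C)C(C)(C)C | intermediate
32 | (Z)-dibutylboron enolate of 31 | CCCCB(CCCC)O/C(=C\c1cc(/C=C/CO[Si](c2ccccc2)(c2ccccc2)C(C)(C)C)cc(OC)c1O[Si](C)(C)C(C)(C)C)N1C(=O)OC[C@@H]1Cc1ccccc1 | intermediate (not isolated)
33 | syn-aldol adduct of 31 and 21 (dihydrobenzofuran 2S,3R; new carbinol carbon S; new α-carbon S; auxiliary S) | COc1cc([C@H]2Oc3c(OC)cc([C@@H](O)[C@H](c4cc(/C=C/CO[Si](c5ccccc5)(c5ccccc5)C(C)(C)C)cc(OC)c4O[Si](C)(C)C(C)(C)C)C(=O)N4C(=O)OC[C@@H]4Cc4ccccc4)cc3[C@@H]2COC(C)=O)ccc1OC(C)=O | intermediate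
34 | (1S,2R)-1-[(2S,3R)-2-(4-hydroxy-3-methoxyphenyl)-3-(hydroxymethyl)-7-methoxy-2,3-dihydro-1-benzofuran-5-yl]-2-{3-methoxy-2-(TBSO)-5-[(E)-3-(TBDPSO)prop-1-en-1-yl]phenyl}propane-1,3-diol | COc1cc([C@H]2Oc3c(OC)cc([C@@H](O)[C@H](c4cc(/C=C/CO[Si](c5ccccc5)(c5ccccc5)C(C)(C)C)cc(OC)c4O[Si](C)(C)C(C)(C)C)CO)cc3[C@@H]2CO)ccc1O | intermediate (not isolated)
35 | (1S,2R)-1-[(2S,3R)-2-(4-hydroxy-3-methoxyphenyl)-3-(hydroxymethyl)-7-methoxy-2,3-dihydro-1-benzofuran-5-yl]-2-{2-hydroxy-3-methoxy-5-[(E)-3-(TBDPSO)prop-1-en-1-yl]phenyl}propane-1,3-diol | COc1cc([C@H]2Oc3c(OC)cc([C@@H](O)[C@H](c4cc(/C=C/CO[Si](c5ccccc5)(c5ccccc5)C(C)(C)C)cc(OC)c4O)CO)cc3[C@@H]2CO)ccc1O | intermediate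
36 | para-alkoxybenzylic cation of 35 at the ring B carbinol carbon (O-alkyl quinone methide cation; remaining centres as in 35) | COc1cc([C@H]2Oc3c(OC)cc([CH+][C@H](c4cc(/C=C/CO[Si](c5ccccc5)(c5ccccc5)C(C)(C)C)cc(OC)c4O)CO)cc3[C@@H]2CO)ccc1O | intermediate (not isolated)
37 | [(2S,3R)-2-[(2S,3R)-2-(4-hydroxy-3-methoxyphenyl)-3-(hydroxymethyl)-7-methoxy-2,3-dihydro-1-benzofuran-5-yl]-7-methoxy-5-[(E)-3-(TBDPSO)prop-1-en-1-yl]-2,3-dihydro-1-benzofuran-3-yl]methanol | COc1cc([C@H]2Oc3c(OC)cc([C@H]4Oc5c(OC)cc(/C=C/CO[Si](c6ccccc6)(c6ccccc6)C(C)(C)C)cc5[C@@H]4CO)cc3[C@@H]2CO)ccc1O | intermediate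
38 | (E)-3-[(2S,3R)-2-[(2S,3R)-2-(4-hydroxy-3-methoxyphenyl)-3-(hydroxymethyl)-7-methoxy-2,3-dihydro-1-benzofuran-5-yl]-3-(hydroxymethyl)-7-methoxy-2,3-dihydro-1-benzofuran-5-yl]prop-2-en-1-ol (CNP0250921.2) | COc1cc([C@H]2Oc3c(OC)cc([C@H]4Oc5c(OC)cc(/C=C/CO)cc5[C@@H]4CO)cc3[C@@H]2CO)ccc1O | target

**Totals**
Total step count: 22.
Longest linear sequence: 14 steps (steps 1–5, 7–11 and 19–22). The ring C branch (steps 12–18) and step 6 run in parallel with it.

**Three steps most likely to fail, with fallbacks**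

Step 10 (fluoride-triggered quinone methide formation and oxa-Michael closure). If the quinone methide forms before the ring B phenoxide is free, it can tautomerise to a stilbene or be trapped by fluoride or water. The fallback changes how the quinone methide is made. It sets out from diol 15 and comes back at 20, skipping step 9. Bu4NF in THF removes both aryl silyl ethers to give the tetraol (1S,2R)-2-(5-bromo-2-hydroxy-3-methoxyphenyl)-1-(4-hydroxy-3-methoxyphenyl)propane-1,3-diol F1. Catalytic TsOH·H2O in MeCN then dehydrates the para-hydroxybenzyl alcohol to the protonated quinone methide, which the ring B phenol traps in the same oxa-Michael sense to give the trans-dihydrobenzofuran diol (2S,3R)-5-bromo-2-(4-hydroxy-3-methoxyphenyl)-3-(hydroxymethyl)-7-methoxy-2,3-dihydro-1-benzofuran F2. Ac2O/pyridine converts this into 20.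

Step 16 (α-arylation next to a bulky ortho silyloxy group). The hindered, electron-rich bromide may add slowly to palladium, so reduction or homocoupling could dominate. The fallback drops the enolate arylation and builds the ring C imide from the ring B series. It sets out from bromo imide 10 and comes back at 31. Commercial (E)-3-(tributylstannyl)prop-2-en-1-ol is silylated (TBDPSCl, imidazole) to the stannane (E)-tert-butyldiphenyl{[3-(tributylstannyl)prop-2-en-1-yl]oxy}silane F3. A Stille coupling of this stannane with 10 (Pd(PPh3)4, toluene, 100 °C) replaces the unhindered bromine para to the silyloxy group and gives 31 directly.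

Step 21 (late acid-mediated closure beside a cinnamyl ether). The acid may ionise the allylic silyl ether or cause oligomerisation. The fallback runs the acid step on a substrate with no allylic oxygen and attaches the side chain last. It sets out from aldehyde 21 (with enolate 13 from 10) and comes back at 38. The aldol of step 19 carried out with 13 gives the bromo aldol adduct F4. LiBH4/MeOH followed by K2CO3/MeOH gives the open bromo diol F5. TsOH·H2O in MeCN closes the second ring to the bromo bis(dihydrobenzofuran) F6. A Stille coupling with (E)-3-(tributylstannyl)prop-2-en-1-ol (Pd(PPh3)4, DMF, 90 °C) then gives 38.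

Further compounds
F1 | step 10 | (1S,2R)-2-(5-bromo-2-hydroxy-3-methoxyphenyl)-1-(4-hydroxy-3-methoxyphenyl)propane-1,3-diol | OC[C@@H](c1cc(Br)cc(OC)c1O)[C@H](O)c1ccc(O)c(OC)c1
F2 | step 10 | (2S,3R)-5-bromo-2-(4-hydroxy-3-methoxyphenyl)-3-(hydroxymethyl)-7-methoxy-2,3-dihydro-1-benzofuran | COc1cc([C@H]2Oc3c(OC)cc(Br)cc3[C@@H]2CO)ccc1O
F3 | step 16 | (E)-tert-butyldiphenyl{[3-(tributylstannyl)prop-2-en-1-yl]oxy}silane | CCCC[Sn](CCCC)(CCCC)/C=C/CO[Si](c1ccccc1)(c1ccccc1)C(C)(C)C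
F4 | step 21 | syn-aldol adduct of 10 and 21 (dihydrobenzofuran 2S,3R; carbinol carbon S; α-carbon S; auxiliary S) | COc1cc([C@H]2Oc3c(OC)cc([C@@H](O)[C@H](c4cc(Br)cc(OC)c4O[Si](C)(C)C(C)(C)C)C(=O)N4C(=O)OC[C@@H]4Cc4ccccc4)cc3[C@@H]2COC(C)=O)ccc1OC(C)=O
F5 | step 21 | (1S,2R)-2-(5-bromo-2-hydroxy-3-methoxyphenyl)-1-[(2S,3R)-2-(4-hydroxy-3-methoxyphenyl)-3-(hydroxymethyl)-7-methoxy-2,3-dihydro-1-benzofuran-5-yl]propane-1,3-diol | COc1cc([C@H]2Oc3c(OC)cc([C@@H](O)[C@H](c4cc(Br)cc(OC)c4O)CO)cc3[C@@H]2CO)ccc1O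
F6 | step 21 | [(2S,3R)-5-bromo-2-[(2S,3R)-2-(4-hydroxy-3-methoxyphenyl)-3-(hydroxymethyl)-7-methoxy-2,3-dihydro-1-benzofuran-5-yl]-7-methoxy-2,3-dihydro-1-benzofuran-3-yl]methanol | COc1cc([C@H]2Oc3c(OC)cc([C@H]4Oc5c(OC)cc(Br)cc5[C@@H]4CO)cc3[C@@H]2CO)ccc1O
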